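## Retrosynthetic overview

- Stereocentre first: alkene 1 is epoxidised by a chiral ketone (dioxirane) catalyst to epoxide 2, which sets the only stereocentre.
- Aryl–CH2 bond: bromophenol 3 is metalated at carbon and oxygen (4, then 5) and opens 2 at its CH2 carbon; dialkoxide 6 is acetylated in the same flask to diacetate 7.
- Ring C–OH bond last: sterically steered C–H borylation of 7 (boronate 8) and oxidation give target 9 without protecting groups.
- No ring is formed in the route; the benzene ring is bought with 3.

Assumptions: several reagent additions in one flask without isolating an intermediate count as one step. "Ketone K" is a new catalyst, prepared separately and not counted. It is the D-glucose-derived spiro-oxazolidinone ketone of the Shi N-aryl type, with aryl = 4-n-dodecylphenyl. The target stereocentre is R by CIP analysis of the given SMILES.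

## Route

Step 1
Reactants: 1 pentadec-1-ene
Product: 2 (2R)-2-tridecyloxirane
Conditions: ketone K (20 mol %), KHSO5 (as 2KHSO5·KHSO4·K2SO4) and K2CO3 added slowly, Bu4NHSO4 (cat.), dimethoxymethane–MeCN–aq. buffer (pH about 8), −10 to 0 °C
Reagents that add atoms: potassium peroxymonosulfate, [K+].[O-]S(=O)(=O)OO
Why: Proposed new method: KHSO5 turns the chiral ketone into a dioxirane that transfers oxygen to the alkene through a spiro transition state, and the 4-dodecylphenyl tail on the oxazolidinone is meant to hold the C13 chain of 1 beside it by lipophilic contact in the aqueous medium, so that one face of the CH=CH2 unit is oxidised and the R centre is set by the catalyst (same sense as (R)-styrene oxide from the parent D-glucose-derived ketones); the closest known reaction type is the Shi ketone-catalysed asymmetric epoxidation, which gives good ee for styrenes and cis-alkenes but only modest ee so far for unbranched 1-alkenes.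

Step 2
Reactants: 2 (2R)-2-tridecyloxirane; 3 2-bromo-6-methoxyphenol
Product: 7 2-[(2R)-2-(acetyloxy)pentadecyl]-6-methoxyphenyl acetate, via dilithio arene 4 (not isolated), via dimagnesio arene 5 (not isolated), via magnesium dialkoxide 6 (not isolated)
Conditions: 3 (1.25 equiv), t-BuLi (3.0 equiv per 3), THF, −78 °C; MgBr2·OEt2 (2.1 equiv per 3), −78 to −30 °C; CuI (10 mol %), 2 (1.0 equiv), −30 to 0 °C; then Ac2O (4 equiv), DMAP (10 mol %), 0 °C to rt
Reagents that add atoms: acetic anhydride, CC(=O)OC(C)=O
Why: Bromine–lithium exchange on the lithium phenoxide puts the carbanion ortho to oxygen, and after transmetalation the aryl Grignard opens the terminal epoxide under CuI catalysis by SN2 at the CH2 carbon (copper-catalysed epoxide arylation), so the C–O stereocentre is not touched and stays R, before Ac2O esterifies both magnesium alkoxides.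

Step 3
Reactants: 7 2-[(2R)-2-(acetyloxy)pentadecyl]-6-methoxyphenyl acetate
Product: 9 (2R)-1-[2-(acetyloxy)-5-hydroxy-3-methoxyphenyl]pentadecan-2-yl acetate, via aryl boronate 8 (not isolated)
Conditions: [Ir(OMe)(cod)]2 (1.5 mol %), 4,4'-di-tert-butyl-2,2'-bipyridine (3 mol %), B2pin2 (1.0 equiv), THF, 80 °C; then KHSO5 (as 2KHSO5·KHSO4·K2SO4), acetone–H2O, 0 °C to rt, 15 min
Reagents that add atoms: potassium peroxymonosulfate, [K+].[O-]S(=O)(=O)OO
Why: Iridium-catalysed aromatic C–H borylation is steered by sterics to the one ring C–H with no ortho substituent (para to the aryl acetate), and the C–B bond is then oxidised to the phenol by peroxymonosulfate under near-neutral conditions that leave both acetates and the remote stereocentre alone (one-pot C–H borylation/oxidation).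

## Compound list

1 | pentadec-1-ene | CCCCCCCCCCCCCC=C | starting material
2 | (2R)-2-tridecyloxirane | CCCCCCCCCCCCC[C@@H]1CO1 | intermediate
3 | 2-bromo-6-methoxyphenol | COc1cccc(Br)c1O | starting material
4 | lithium 2-lithio-6-methoxyphenolate | COc1cccc([Li])c1O[Li] | intermediate
5 | [2-(bromomagnesiooxy)-3-methoxyphenyl]magnesium bromide | COc1cccc([Mg]Br)c1O[Mg]Br | intermediate
6 | bis(bromomagnesium) salt of 2-[(2R)-2-hydroxypentadecyl]-6-methoxyphenol | CCCCCCCCCCCCC[C@H](Cc1cccc(OC)c1O[Mg]Br)O[Mg]Br | intermediate
7 | 2-[(2R)-2-(acetyloxy)pentadecyl]-6-methoxyphenyl acetate | CCCCCCCCCCCCC[C@H](Cc1cccc(OC)c1OC(C)=O)OC(C)=O | intermediate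
8 | (2R)-1-[2-(acetyloxy)-3-methoxy-5-(4,4,5,5-tetramethyl-1,3,2-dioxaborolan-2-yl)phenyl]pentadecan-2-yl acetate | CCCCCCCCCCCCC[C@H](Cc1cc(B2OC(C)(C)C(C)(C)O2)cc(OC)c1OC(C)=O)OC(C)=O | intermediate
9 | (2R)-1-[2-(acetyloxy)-5-hydroxy-3-methoxyphenyl]pentadecan-2-yl acetate | CCCCCCCCCCCCC[C@H](Cc1cc(O)cc(OC)c1OC(C)=O)OC(C)=O | target

## Step count and risks

Total steps: 3. Longest linear sequence: 3 (1 → 2 → 7 → 9).

Steps most likely to fail:

**Step 1 (the proposed new epoxidation; risk: low ee on an unbranched 1-alkene).** The fallback uses known chemistry and does not use 1. Pentadecanal F1 is α-chlorinated with N-chlorosuccinimide and (2R,5R)-2,5-diphenylpyrrolidine (10 mol %, CH2Cl2, rt; enamine catalysis) to (2S)-2-chloropentadecanal F2. This is reduced in the same flask with NaBH4 (MeOH, 0 °C) to (2S)-2-chloropentadecan-1-ol F3. KOH (EtOH–H2O) then closes the ring by intramolecular SN2 with inversion, and the fallback comes back to the route at 2. The (2R,5R) → (2S) sense rests on my steric model and recollection of the reported outcome; if it proves opposite, the (2S,5S) catalyst is used.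

**Step 2 (risk: the unprotected C,O-dimetalated arene couples poorly or the in-flask acetylation is incomplete).** The fallback sets out from 3, which is protected with MOMCl and i-Pr2NEt as 1-bromo-3-methoxy-2-(methoxymethoxy)benzene F4. F4 is converted with Mg in THF into its Grignard reagent and added to 2 with CuI (10 mol %), giving (2R)-1-[3-methoxy-2-(methoxymethoxy)phenyl]pentadecan-2-ol F5. HCl in MeOH frees 2-[(2R)-2-hydroxypentadecyl]-6-methoxyphenol F6. Ac2O, pyridine and DMAP then give the diacetate, and the fallback comes back at 7.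

**Step 3 (risk: borylation next to OMe as a side reaction, or loss of the aryl acetate on oxidation).** The fallback sets out from 7 and goes through the quinone.
- NH4OAc in aqueous MeOH removes only the aryl acetate, giving (2R)-1-(2-hydroxy-3-methoxyphenyl)pentadecan-2-yl acetate F7.
- (KSO3)2NO with KH2PO4 in acetone–H2O oxidises the free phenol to (2R)-1-(5-methoxy-3,6-dioxocyclohexa-1,4-dien-1-yl)pentadecan-2-yl acetate F8.
- Zn, Ac2O and NaOAc reduce F8 to (2R)-1-(2,5-dihydroxy-3-methoxyphenyl)pentadecan-2-yl acetate F9, which is acetylated in the flask to (2R)-1-[2,5-bis(acetyloxy)-3-methoxyphenyl]pentadecan-2-yl acetate F10.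
- NH4OAc (1 equiv, aqueous MeOH, 0 °C, short time) cleaves the unhindered ring acetate first (this selectivity over the flanked acetate is expected on steric grounds, not certain), and the fallback comes back at 9.

## Further compounds

F1 | step 1 | pentadecanal | CCCCCCCCCCCCCCC=O
F2 | step 1 | (2S)-2-chloropentadecanal | CCCCCCCCCCCCC[C@H](Cl)C=O
F3 | step 1 | (2S)-2-chloropentadecan-1-ol | CCCCCCCCCCCCC[C@H](Cl)CO
F4 | step 2 | 1-bromo-3-methoxy-2-(methoxymethoxy)benzene | COCOc1c(Br)cccc1OC
F5 | step 2 | (2R)-1-[3-methoxy-2-(methoxymethoxy)phenyl]pentadecan-2-ol | CCCCCCCCCCCCC[C@H](Cc1cccc(OC)c1OCOC)O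
F6 | step 2 | 2-[(2R)-2-hydroxypentadecyl]-6-methoxyphenol | CCCCCCCCCCCCC[C@H](Cc1cccc(OC)c1O)O
F7 | step 3 | (2R)-1-(2-hydroxy-3-methoxyphenyl)pentadecan-2-yl acetate | CCCCCCCCCCCCC[C@H](Cc1cccc(OC)c1O)OC(C)=O
F8 | step 3 | (2R)-1-(5-methoxy-3,6-dioxocyclohexa-1,4-dien-1-yl)pentadecan-2-yl acetate | CCCCCCCCCCCCC[C@H](CC1=CC(=O)C=C(OC)C1=O)OC(C)=O
F9 | step 3 | (2R)-1-(2,5-dihydroxy-3-methoxyphenyl)pentadecan-2-yl acetate | CCCCCCCCCCCCC[C@H](Cc1cc(O)cc(OC)c1O)OC(C)=O
F10 | step 3 | (2R)-1-[2,5-bis(acetyloxy)-3-methoxyphenyl]pentadecan-2-yl acetate | CCCCCCCCCCCCC[C@H](Cc1cc(OC(C)=O)cc(OC)c1OC(C)=O)OC(C)=O
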